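**Assumption:** the target SMILES has no stereocentres (Gardenin C is achiral, C20H20O9), so there is no enantiomer to control. The only stereo-element in the route is the E-alkene of the chalcone, which is consumed on cyclisation. Both starting materials are assumed to be catalogue items.

## Retrosynthetic overview
1. Gardenin C ⇒ its 5-O-methyl ether: the 5-OMe peri to the C4 carbonyl is the one methyl ether that can be removed selectively, so it is cleaved last.
2. Flavone C-ring (C2–O1 bond and C2=C3) ⇒ 2'-hydroxychalcone by oxidative cyclisation.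
3. Chalcone Cα=Cβ ⇒ Claisen–Schmidt condensation of 2'-hydroxy-3',4',5',6'-tetramethoxyacetophenone with 3-hydroxy-4,5-dimethoxybenzaldehyde, used unprotected.
4. Ring order: A and B rings are purchased fully oxygenated; only the pyranone C-ring is built (step 2).

## Route

**Step 1**
Reactants: 1, 1-(2-hydroxy-3,4,5,6-tetramethoxyphenyl)ethan-1-one; 2, 3-hydroxy-4,5-dimethoxybenzaldehyde
Product: 3, (E)-1-(2-hydroxy-3,4,5,6-tetramethoxyphenyl)-3-(3-hydroxy-4,5-dimethoxyphenyl)prop-2-en-1-one
Conditions: 1 (1.0 eq), 2 (1.2 eq), 50% aq. KOH (about 10 eq), EtOH, N2, rt, 24–48 h; then ice/2 M HCl to pH 2–3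
Reagents that add atoms: none
Why: Claisen–Schmidt aldol condensation; the phenoxide of 2 is meta to the CHO, so it does not deactivate the aldehyde by resonance and needs no protection, and E1cB dehydration gives the conjugated E-enone (any flavanone formed also converges in step 2).

**Step 2**
Reactants: 3, the chalcone
Product: 4, 2-(3-hydroxy-4,5-dimethoxyphenyl)-5,6,7,8-tetramethoxy-4H-chromen-4-one (3'-hydroxy-5,6,7,8,4',5'-hexamethoxyflavone)
Conditions: I2 (0.1 eq), DMSO, 130 °C, 2–3 h; aq. Na2S2O3 work-up
Reagents that add atoms: none
Why: I2/DMSO oxidative cyclisation (6-endo oxa-Michael of the only ortho-OH, then α-iodination and HI elimination, with DMSO reoxidising HI); the regiochemistry is unambiguous because the other ortho oxygen is methylated, and catalytic iodine limits B-ring iodination.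

**Step 3**
Reactants: 4, 3'-hydroxy-5,6,7,8,4',5'-hexamethoxyflavone
Product: 5, Gardenin C, 5-hydroxy-2-(3-hydroxy-4,5-dimethoxyphenyl)-6,7,8-trimethoxy-4H-chromen-4-one
Conditions: conc. HCl/EtOH (about 1:4 v/v, about 2.5 M HCl), reflux, 24–48 h, followed by HPLC
Reagents that add atoms: none
Why: selective acid-mediated demethylation of the peri 5-OMe (the protonated C4 carbonyl activates it for chloride SN2 at methyl and the product is a chelated phenol), as in nobiletin → 5-demethylnobiletin; the other five OMe groups and the free 3'-OH are inert to aqueous HCl, and any Wessely–Moser ring opening is degenerate for a 6,7,8-trimethoxy pattern.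

## Compound list
1 | 1-(2-hydroxy-3,4,5,6-tetramethoxyphenyl)ethan-1-one | CC(=O)c1c(O)c(OC)c(OC)c(OC)c1OC | starting material
2 | 3-hydroxy-4,5-dimethoxybenzaldehyde | COc1cc(C=O)cc(O)c1OC | starting material
3 | (E)-1-(2-hydroxy-3,4,5,6-tetramethoxyphenyl)-3-(3-hydroxy-4,5-dimethoxyphenyl)prop-2-en-1-one | COc1cc(/C=C/C(=O)c2c(O)c(OC)c(OC)c(OC)c2OC)cc(O)c1OC | intermediate
4 | 2-(3-hydroxy-4,5-dimethoxyphenyl)-5,6,7,8-tetramethoxy-4H-chromen-4-one | COc1cc(-c2cc(=O)c3c(OC)c(OC)c(OC)c(OC)c3o2)cc(O)c1OC | intermediate
5 | Gardenin C, 5-hydroxy-2-(3-hydroxy-4,5-dimethoxyphenyl)-6,7,8-trimethoxy-4H-chromen-4-one | COc1cc(-c2cc(=O)c3c(O)c(OC)c(OC)c(OC)c3o2)cc(O)c1OC | target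

## Summary
Total steps: 3. Longest linear sequence: 3.

Steps most likely to fail, with fallbacks that change the approach:
1. **Step 3 (stalled or over-demethylation).** Move the demethylation to the start: treat 1 with BCl3 to give the symmetrical 2',6'-dihydroxy-3',4',5'-trimethoxyacetophenone, then condense with 2 and cyclise with I2/DMSO. Either ortho-OH closes to the same flavone, so the 5-OH is delivered with no late-stage ether cleavage.
2. **Step 1 (sluggish condensation of the hindered ketone with a free-phenol aldehyde).** Switch to a Baker–Venkataraman sequence: O-acylate 1 with 3-(benzyloxy)-4,5-dimethoxybenzoyl chloride, migrate the acyl group with KOH/pyridine to the 1,3-diketone, cyclodehydrate with H2SO4/AcOH, then remove the benzyl and 5-methyl groups together with BCl3.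
3. **Step 2 (B-ring iodination of the free phenol, or stalling at the flavanone).** Split into two stages: isomerise 3 to the flavanone (NaOAc, EtOH, reflux) and dehydrogenate with DDQ in dioxane. Alternatively, use the Baker–Venkataraman route above, which needs no oxidation.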